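**Plan**

1. Retrosynthetic cuts, in order: the two peri O–H / quinone C=O pairs (back to a 1,4,5,8-tetrakis(methoxymethoxy)naphthalene), then the ester C(=O)–O bond (to 3-acetoxy-3-methylbutanoic acid), then the bond from ring carbon C2 to the carbinol carbon.
2. Enabling feature: the stereocentre is a secondary carbinol CH bonded directly to ring carbon C2. Its C–O bond can therefore be a masked C–B bond, and C2 can arrive by a 1,2-shift from boron onto a lithiated O–CH2 carbon. Boron is bonded to both fragments in the key intermediate and is absent from the target.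
3. Second feature: C2, C3, C6 and C7 of the 1,4,5,8-tetraoxygenated naphthalene are symmetry-equivalent, and the two rings of the naphthazarin interconvert by tautomerism. Ring metalation and the final ring oxidation therefore need no regiocontrol.
4. Forward order: naphthazarin → tetra-MOM naphthalene → ring boronate; 4-methylpent-3-en-1-ol → hindered benzoate; the two are joined by lithiation–borylation–oxidation; the alcohol is acylated; Ce(IV) oxidation and acetal hydrolysis unveil the naphthazarin last. No ring is built; both rings come from naphthazarin.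
5. Stereochemistry: the single (R) centre comes from (−)-sparteine-controlled deprotonation, carried through retention (C–B formation), inversion (1,2-shift) and retention (C–B oxidation). No later step breaks a bond at this carbon.

Key step: step 4

Assumption: the 2-substituted quinoid form drawn for the target and its 6-substituted naphthazarin tautomer are one compound (fast proton tautomerism); the (R) centre corresponds to the shikonin series.

**Route**

Step 1
Reactants: 1 naphthazarin (5,8-dihydroxy-1,4-naphthoquinone)
Product: 3 1,4,5,8-tetrakis(methoxymethoxy)naphthalene, via leuconaphthazarin 2 (not isolated)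
Conditions: Na2S2O4, EtOAc/H2O, rt, Ar; organic phase dried and concentrated; NaH (5 equiv), MOMCl (5 equiv), DMF, 0 °C to rt, Ar
Reagents that add atoms: chloromethyl methyl ether (MOMCl), COCCl
Why: Reductive alkylation of a quinone: dithionite should give the leuco form, whose four oxygens are then O-alkylated (Williamson) under exclusion of air, with aromatisation of the diketo tautomer driving O- over C-alkylation.

Step 2
Reactants: 3 1,4,5,8-tetrakis(methoxymethoxy)naphthalene
Product: 5 4,4,5,5-tetramethyl-2-[1,4,5,8-tetrakis(methoxymethoxy)naphthalen-2-yl]-1,3,2-dioxaborolane, via aryllithium 4 (not isolated)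
Conditions: n-BuLi (1.05 equiv), THF, −78 to 0 °C; i-PrOBpin, −78 °C to rt; H2O
Reagents that add atoms: 2-isopropoxy-4,4,5,5-tetramethyl-1,3,2-dioxaborolane, CC(C)OB1OC(C)(C)C(C)(C)O1
Why: Directed ortho-metalation by a methoxymethoxy group followed by borylation; the four ring C–H positions are equivalent, so one equivalent of base should give a single mono-lithio species.

Step 3
Reactants: 6 4-methylpent-3-en-1-ol; 7 2,4,6-triisopropylbenzoic acid
Product: 8 4-methylpent-3-en-1-yl 2,4,6-triisopropylbenzoate
Conditions: PPh3, DIAD, THF, 0 °C to rt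
Reagents that add atoms: none
Why: Mitsunobu esterification of a primary alcohol with a hindered acid; the resulting benzoate is the directing and leaving group for step 4 and its carbonyl is shielded against attack by alkyllithiums.

Step 4
Reactants: 8 4-methylpent-3-en-1-yl 2,4,6-triisopropylbenzoate; 5 4,4,5,5-tetramethyl-2-[1,4,5,8-tetrakis(methoxymethoxy)naphthalen-2-yl]-1,3,2-dioxaborolane
Product: 12 (R)-4-methyl-1-[1,4,5,8-tetrakis(methoxymethoxy)naphthalen-2-yl]pent-3-en-1-ol, via lithiated benzoate 9 (not isolated), via boronate complex 10 (not isolated), via benzylic boronic ester 11 (not isolated)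
Conditions: 8, (−)-sparteine, s-BuLi, Et2O, −78 °C, 5 h; 5 (THF/Et2O), −78 °C, 1 h, then reflux; then 2 M NaOH, 30% H2O2, THF, 0 °C to rt
Reagents that add atoms: hydrogen peroxide, OO
Why: s-BuLi·(−)-sparteine should remove the pro-S hydrogen of the O–CH2 group of 8 (carbonyl-directed, dipole-stabilised lithiation) to give the configurationally stable carbenoid 9, which adds to the boron of 5 with retention to form boronate 10. On warming, the naphthyl group shifts from boron to carbon anti to the departing triisopropylbenzoate (inversion at carbon), which forms the bond between ring carbon C2 and the future carbinol carbon and gives boronic ester 11; alkaline peroxide then replaces boron by oxygen with retention. The closest known reaction type is the asymmetric lithiation–borylation (Matteson-type 1,2-metalate rearrangement) of aryl pinacol boronates with sparteine-lithiated primary benzoates or carbamates, followed by oxidation. No ring is closed. The single new stereocentre is under reagent control by (−)-sparteine, and the retention/inversion/retention sequence should translate the (S)-carbenoid into the (R)-alcohol. The step needs deprotonation at O–CH2 rather than at allylic or ring positions, secured by the ester-directed complex and the attack-resistant triisopropylbenzoyl group, and carbon rather than oxygen migration, secured by the aryl group being the only carbon ligand on boron.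

Step 5
Reactants: 13 3-hydroxy-3-methylbutanoic acid
Product: 14 3-acetoxy-3-methylbutanoic acid
Conditions: AcCl (neat, excess), 0 °C to rt; volatiles removed
Reagents that add atoms: acetyl chloride, CC(=O)Cl
Why: O-acetylation of a hydroxy acid with neat acyl chloride, a standard way to acylate tertiary hydroxy acids without base and therefore without β-elimination.

Step 6
Reactants: 12 (R)-4-methyl-1-[1,4,5,8-tetrakis(methoxymethoxy)naphthalen-2-yl]pent-3-en-1-ol; 14 3-acetoxy-3-methylbutanoic acid
Product: 15 (R)-4-methyl-1-[1,4,5,8-tetrakis(methoxymethoxy)naphthalen-2-yl]pent-3-en-1-yl 3-acetoxy-3-methylbutanoate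
Conditions: DCC, DMAP (cat.), CH2Cl2, 0 °C to rt
Reagents that add atoms: none
Why: Steglich esterification at the alcohol oxygen leaves the C–O bond of the stereocentre intact; acylating before unveiling keeps the acyl transfer away from the quinone and blocks oxidation or cyclisation of the free carbinol.

Step 7
Reactants: 15 (R)-4-methyl-1-[1,4,5,8-tetrakis(methoxymethoxy)naphthalen-2-yl]pent-3-en-1-yl 3-acetoxy-3-methylbutanoate
Product: 18 (R)-1-(5,8-dihydroxy-1,4-dioxo-1,4-dihydronaphthalen-2-yl)-4-methylpent-3-en-1-yl 3-acetoxy-3-methylbutanoate (target), via quinoid-ring-substituted bis-MOM quinone 16 (not isolated), via benzenoid-ring-substituted bis-MOM quinone 17 (not isolated)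
Conditions: CAN (2.2 equiv), MeCN/H2O 4:1, 0 °C; extraction (EtOAc); crude in THF/2 M aq HCl 4:1, rt
Reagents that add atoms: water, O
Why: Ce(IV) oxidative dealkylation of a hydroquinone bis-ether should convert one ring (either one, giving 16 or 17 or both) directly to the quinone, after which the two remaining peri acetal ethers, now on an electron-poor ring next to a quinone carbonyl, hydrolyse under mild acid; 16 and 17 converge on the same naphthazarin, and no free hydroquinone carrying the acyloxyalkyl group (which could expel the carboxylate) is ever formed.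

**Compound list**

1 | naphthazarin (5,8-dihydroxy-1,4-naphthoquinone) | O=C1C=CC(=O)c2c(O)ccc(O)c12 | starting material
2 | leuconaphthazarin (5,8-dihydroxy-2,3-dihydronaphthalene-1,4-dione) | O=C1CCC(=O)c2c(O)ccc(O)c12 | intermediate
3 | 1,4,5,8-tetrakis(methoxymethoxy)naphthalene | COCOc1ccc(OCOC)c2c(OCOC)ccc(OCOC)c12 | intermediate
4 | 2-lithio-1,4,5,8-tetrakis(methoxymethoxy)naphthalene | [Li]c1cc(OCOC)c2c(OCOC)ccc(OCOC)c2c1OCOC | intermediate
5 | 4,4,5,5-tetramethyl-2-[1,4,5,8-tetrakis(methoxymethoxy)naphthalen-2-yl]-1,3,2-dioxaborolane | CC1(C)OB(OC1(C)C)c1cc(OCOC)c2c(OCOC)ccc(OCOC)c2c1OCOC | intermediate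
6 | 4-methylpent-3-en-1-ol | CC(C)=CCCO | starting material
7 | 2,4,6-triisopropylbenzoic acid | CC(C)c1cc(C(C)C)c(C(=O)O)c(C(C)C)c1 | starting material
8 | 4-methylpent-3-en-1-yl 2,4,6-triisopropylbenzoate | CC(C)=CCCOC(=O)c1c(C(C)C)cc(C(C)C)cc1C(C)C | intermediate
9 | (S)-1-lithio-4-methylpent-3-en-1-yl 2,4,6-triisopropylbenzoate (as its (−)-sparteine complex) | [Li][C@@H](CC=C(C)C)OC(=O)c1c(C(C)C)cc(C(C)C)cc1C(C)C | intermediate
10 | lithium (S)-configured boronate complex: pinacolato[1,4,5,8-tetrakis(methoxymethoxy)naphthalen-2-yl][4-methyl-1-(2,4,6-triisopropylbenzoyloxy)pent-3-en-1-yl]borate | [Li+].CC1(C)O[B-](OC1(C)C)(c1cc(OCOC)c2c(OCOC)ccc(OCOC)c2c1OCOC)[C@@H](CC=C(C)C)OC(=O)c1c(C(C)C)cc(C(C)C)cc1C(C)C | intermediate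
11 | (R)-4,4,5,5-tetramethyl-2-{4-methyl-1-[1,4,5,8-tetrakis(methoxymethoxy)naphthalen-2-yl]pent-3-en-1-yl}-1,3,2-dioxaborolane | CC1(C)OB(OC1(C)C)[C@H](CC=C(C)C)c1cc(OCOC)c2c(OCOC)ccc(OCOC)c2c1OCOC | intermediate
12 | (R)-4-methyl-1-[1,4,5,8-tetrakis(methoxymethoxy)naphthalen-2-yl]pent-3-en-1-ol | O[C@H](CC=C(C)C)c1cc(OCOC)c2c(OCOC)ccc(OCOC)c2c1OCOC | intermediate
13 | 3-hydroxy-3-methylbutanoic acid | CC(C)(O)CC(=O)O | starting material
14 | 3-acetoxy-3-methylbutanoic acid | CC(=O)OC(C)(C)CC(=O)O | intermediate
15 | (R)-4-methyl-1-[1,4,5,8-tetrakis(methoxymethoxy)naphthalen-2-yl]pent-3-en-1-yl 3-acetoxy-3-methylbutanoate | CC(=O)OC(C)(C)CC(=O)O[C@H](CC=C(C)C)c1cc(OCOC)c2c(OCOC)ccc(OCOC)c2c1OCOC | intermediate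
16 | (R)-1-[5,8-bis(methoxymethoxy)-1,4-dioxo-1,4-dihydronaphthalen-2-yl]-4-methylpent-3-en-1-yl 3-acetoxy-3-methylbutanoate | CC(=O)OC(C)(C)CC(=O)O[C@H](CC=C(C)C)C1=CC(=O)c2c(OCOC)ccc(OCOC)c2C1=O | intermediate
17 | (R)-1-[1,4-bis(methoxymethoxy)-5,8-dioxo-5,8-dihydronaphthalen-2-yl]-4-methylpent-3-en-1-yl 3-acetoxy-3-methylbutanoate | CC(=O)OC(C)(C)CC(=O)O[C@H](CC=C(C)C)c1cc(OCOC)c2C(=O)C=CC(=O)c2c1OCOC | intermediate
18 | (R)-1-(5,8-dihydroxy-1,4-dioxo-1,4-dihydronaphthalen-2-yl)-4-methylpent-3-en-1-yl 3-acetoxy-3-methylbutanoate | CC(=O)OC(C)(C)CC(=O)O[C@H](CC=C(C)C)C1=CC(=O)c2c(O)ccc(O)c2C1=O | target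

**Step count and risks**

Total steps: 7. Longest linear sequence: 5 steps (1, 2, 4, 6, 7).

Steps most likely to fail:

Step 4. The process at risk is slow formation of the hindered, ortho-substituted boronate and incomplete 1,2-migration, with erosion of enantiopurity if the carbenoid warms before it is trapped. The fallback uses known chemistry, sets out from 3 and returns at 12. Compound 3 is lithiated as in step 2 to give 4, which is acylated with N-methoxy-N-methyl-4-methylpent-3-enamide F1 (prepared from commercial 4-methylpent-3-enoic acid, MeNHOMe·HCl and EDC) to give the aryl ketone 4-methyl-1-[1,4,5,8-tetrakis(methoxymethoxy)naphthalen-2-yl]pent-3-en-1-one F2. Reduction of this ketone with (+)-B-chlorodiisopinocampheylborane (THF, −25 °C), with the aryl group as the large substituent, should give the (R)-alcohol 12.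

Step 7. The processes at risk are loss of acetic acid from the tertiary acetate or ester cleavage during the acid hydrolysis of the acetals, and oxidation of the trisubstituted alkene by Ce(IV). The fallback sets out from 12 and returns at 18, so that the acyl fragment never meets oxidant or acid. Alcohol 12 is oxidised with CAN (MeCN/H2O, 0 °C) to 2-[(R)-1-hydroxy-4-methylpent-3-en-1-yl]-5,8-bis(methoxymethoxy)-1,4-naphthoquinone F3 and/or its ring isomer 6-[(R)-1-hydroxy-4-methylpent-3-en-1-yl]-5,8-bis(methoxymethoxy)-1,4-naphthoquinone F4. Acetal hydrolysis (aq HCl/THF) should then give shikonin F5. Its side-chain hydroxyl is acylated with 14 (DCC, DMAP, CH2Cl2, 0 °C) in preference to the chelated peri phenols, to give 18.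

Step 6. The processes at risk are β-elimination of acetate from the activated acyl intermediate (which would give the 3-methylbut-2-enoate) and slow acylation of the hindered alcohol. The fallback sets out from 12 and returns at 15 by building the acyl chain on the substrate. Alcohol 12 is acetylated (Ac2O, pyridine, DMAP) to (R)-4-methyl-1-[1,4,5,8-tetrakis(methoxymethoxy)naphthalen-2-yl]pent-3-en-1-yl acetate F6. Its lithium enolate (LDA, THF, −78 °C) is added to acetone to give (R)-4-methyl-1-[1,4,5,8-tetrakis(methoxymethoxy)naphthalen-2-yl]pent-3-en-1-yl 3-hydroxy-3-methylbutanoate F7. Acetylation of the tertiary hydroxyl (Ac2O, Et3N, DMAP, rt) should give 15.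

**Further compounds**

F1 | step 4 | N-methoxy-N-methyl-4-methylpent-3-enamide | CC(C)=CCC(=O)N(C)OC
F2 | step 4 | 4-methyl-1-[1,4,5,8-tetrakis(methoxymethoxy)naphthalen-2-yl]pent-3-en-1-one | CC(C)=CCC(=O)c1cc(OCOC)c2c(OCOC)ccc(OCOC)c2c1OCOC
F3 | step 7 | 2-[(R)-1-hydroxy-4-methylpent-3-en-1-yl]-5,8-bis(methoxymethoxy)-1,4-naphthoquinone | O[C@H](CC=C(C)C)C1=CC(=O)c2c(OCOC)ccc(OCOC)c2C1=O
F4 | step 7 | 6-[(R)-1-hydroxy-4-methylpent-3-en-1-yl]-5,8-bis(methoxymethoxy)-1,4-naphthoquinone | O[C@H](CC=C(C)C)c1cc(OCOC)c2C(=O)C=CC(=O)c2c1OCOC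
F5 | step 7 | shikonin, 5,8-dihydroxy-2-[(R)-1-hydroxy-4-methylpent-3-en-1-yl]-1,4-naphthoquinone | O[C@H](CC=C(C)C)C1=CC(=O)c2c(O)ccc(O)c2C1=O
F6 | step 6 | (R)-4-methyl-1-[1,4,5,8-tetrakis(methoxymethoxy)naphthalen-2-yl]pent-3-en-1-yl acetate | CC(=O)O[C@H](CC=C(C)C)c1cc(OCOC)c2c(OCOC)ccc(OCOC)c2c1OCOC
F7 | step 6 | (R)-4-methyl-1-[1,4,5,8-tetrakis(methoxymethoxy)naphthalen-2-yl]pent-3-en-1-yl 3-hydroxy-3-methylbutanoate | CC(C)(O)CC(=O)O[C@H](CC=C(C)C)c1cc(OCOC)c2c(OCOC)ccc(OCOC)c2c1OCOC
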